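**Plan**

- Retrosynthesis first cuts the six O–alkyl bonds and the two aryl–acetyl bonds, leaving a hexa-ether diarylmethane in which each ring keeps one unsubstituted carbon.
- Ring B has oxygen on three alternating ring carbons, and the carbons between them carry the methyl group, the bridging CH2 and (later) the acetyl group. This pattern lets ring B be cut at C(OH)–C(CH3) and C(OEt)–C(CH2Ar) into a 2-benzyl-3-ethoxycyclobutenone and 1-ethoxypropyne.
- The cyclobutenone is cut into ketene and an aryl-propargyl ynol ether, which goes back through a 3-arylpropanoate ester and an aldehyde to 2,4,6-trimethoxytoluene (ring A, bought).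
- Forward: ring A, then a three-carbon chain, the ynol ether, the four-membered ring, ring B by benzannulation, O-methylation, two acetyl groups, and removal of six alkyl groups.
- Stereochemistry: the target has no stereocentre. The only transient one (in the vinylcyclobutenone) is racemic and is destroyed in the same flask.

Key step: step 6

Remark: the target is achiral and is drawn as the hexaphenol diketone; ketene is taken as a gas stream from pyrolysis of acetone.

**Step 1**
Reactants: 1 2,4,6-trimethoxytoluene
Product: 2 2,4,6-trimethoxy-3-methylbenzaldehyde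
Conditions: POCl3, DMF, 0 °C → rt; then H2O, 50 °C
Reagents that add atoms: N,N-dimethylformamide CN(C)C=O; water O
Why: Vilsmeier–Haack formylation should occur at one of the two equivalent free carbons of the strongly activated ring, and the new formyl group deactivates the ring enough to stop a second substitution.

**Step 2**
Reactants: 2 2,4,6-trimethoxy-3-methylbenzaldehyde
Product: 3 ethyl (E)-3-(2,4,6-trimethoxy-3-methylphenyl)prop-2-enoate
Conditions: (EtO)2P(O)CH2CO2Et, NaH, THF, 0 °C → reflux
Reagents that add atoms: triethyl phosphonoacetate CCOC(=O)CP(=O)(OCC)OCC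
Why: Horner–Wadsworth–Emmons olefination with the stabilised phosphonate anion should give the E-cinnamate, whose geometry does not matter because the double bond is hydrogenated next.

**Step 3**
Reactants: 3 ethyl (E)-3-(2,4,6-trimethoxy-3-methylphenyl)prop-2-enoate
Product: 4 ethyl 3-(2,4,6-trimethoxy-3-methylphenyl)propanoate
Conditions: H2 (1 atm), 10% Pd/C, EtOAc, rt
Reagents that add atoms: none
Why: Heterogeneous catalytic hydrogenation of the conjugated C=C bond over palladium on carbon should leave the ester and the aryl ethers untouched.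

**Step 4**
Reactants: 4 ethyl 3-(2,4,6-trimethoxy-3-methylphenyl)propanoate
Product: 6 2-(3-ethoxyprop-2-yn-1-yl)-1,3,5-trimethoxy-4-methylbenzene, via ketene acetal phosphate 5 (not isolated)
Conditions: LiN(iPr)2, THF, −78 °C; ClP(O)(OEt)2, −78 → 0 °C; then t-BuLi (2.2 equiv), −100 → −78 °C; aq NaHCO3
Reagents that add atoms: none
Why: O-phosphorylation of the lithium ester enolate followed by base-induced β-elimination of diethyl phosphate (the enol phosphate route from ethyl esters to 1-ethoxyalkynes) should give the ynol ether with the ester's own ethoxy group, and it avoids a 2,4,6-trialkoxybenzyl halide, which would ionise and alkylate its own ring.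

**Step 5**
Reactants: 6 2-(3-ethoxyprop-2-yn-1-yl)-1,3,5-trimethoxy-4-methylbenzene
Product: 7 3-ethoxy-2-(2,4,6-trimethoxy-3-methylbenzyl)cyclobut-2-en-1-one
Conditions: CH2=C=O (gas, from acetone pyrolysis), CH2Cl2, 0 °C → rt
Reagents that add atoms: ketene C=C=O
Why: Thermal (2+2) cycloaddition of ketene with an ynol ether, the standard entry to 3-alkoxycyclobutenones, should join the nucleophilic benzyl-bearing alkyne carbon to the ketene carbonyl carbon and so give only the 2-benzyl-3-ethoxy isomer.

**Step 6**
Reactants: 7 3-ethoxy-2-(2,4,6-trimethoxy-3-methylbenzyl)cyclobut-2-en-1-one; 8 1-ethoxyprop-1-yne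
Product: 13 3,5-diethoxy-2-methyl-4-(2,4,6-trimethoxy-3-methylbenzyl)phenol, via vinylketene 9 (not isolated), via vinylcyclobutenone 10 (not isolated), via dienylketene 11 (not isolated), via cyclohexadienone 12 (not isolated)
Conditions: 8 (3 equiv), toluene, 85 °C, sealed tube
Reagents that add atoms: none
Why: Heating should open 7 by 4-electron electrocyclic ring opening to vinylketene 9, whose ketene C=C bond adds (2+2) to ynol ether 8 to give the 4-vinylcyclobutenone 10; this opens again to dienylketene 11, which closes ring B by thermal disrotatory 6-electron electrocyclisation between the ketene carbon and the terminal CH2 to give cyclohexadienone 12, and enolisation gives phenol 13. The closest known reaction type is the Danheiser aromatic annulation of cyclobutenones with alkoxy- and siloxyalkynes. No stereocentre is set: the quaternary carbon of 10 is racemic and becomes sp2 on ring opening, and a wrongly configured dienylketene can revert to 10 and reopen. The selectivity needed is regiochemical and is secured by the polarisation of the ynol ether, whose methyl-bearing carbon is the nucleophilic one and bonds to the ketene carbonyl carbon, so the ethoxy carbon bonds to the benzyl-bearing carbon and the three oxygens end up on alternating ring carbons. The CH2 of the cyclobutenone supplies the proton for aromatisation and remains as the only unsubstituted carbon of ring B, ready for the acetyl group. A brief KOH/MeOH treatment of the crude product should return the phenol from any aryl ester formed when 13 traps 9.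

**Step 7**
Reactants: 13 3,5-diethoxy-2-methyl-4-(2,4,6-trimethoxy-3-methylbenzyl)phenol
Product: 14 1,3-diethoxy-5-methoxy-4-methyl-2-(2,4,6-trimethoxy-3-methylbenzyl)benzene
Conditions: MeI, K2CO3, acetone, reflux
Reagents that add atoms: iodomethane CI
Why: Williamson O-methylation of the single phenol should make ring B a trialkoxyarene like ring A, so that both rings behave alike in the acylation and no aryl acetate forms there.

**Step 8**
Reactants: 14 1,3-diethoxy-5-methoxy-4-methyl-2-(2,4,6-trimethoxy-3-methylbenzyl)benzene
Product: 15 1-[3-(3-acetyl-2,4,6-trimethoxy-5-methylbenzyl)-2,4-diethoxy-6-methoxy-5-methylphenyl]ethan-1-one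
Conditions: AcCl (3 equiv), SnCl4 (3 equiv), CH2Cl2, −20 → 0 °C
Reagents that add atoms: acetyl chloride CC(Cl)=O
Why: Friedel–Crafts acylation should take place on each ring at its only unsubstituted carbon, which lies between two alkoxy groups and para to a third, while the mild Lewis acid at low temperature is meant to spare the ethers and the diarylmethane bridge.

**Step 9**
Reactants: 15 1-[3-(3-acetyl-2,4,6-trimethoxy-5-methylbenzyl)-2,4-diethoxy-6-methoxy-5-methylphenyl]ethan-1-one
Product: 16 bis(3-acetyl-2,4,6-trihydroxy-5-methylphenyl)methane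
Conditions: BBr3 (12 equiv), CH2Cl2, −78 °C → rt; then H2O
Reagents that add atoms: none
Why: Lewis acid-mediated cleavage of aryl alkyl ethers by BBr3 (bromide attack on the O-alkyl carbon of the boron–ether complex) should remove all four methyl and both ethyl groups, and the acetyl groups lower the acid sensitivity of the bridge.

**Compound list**

1 | 2,4,6-trimethoxytoluene | Cc1c(OC)cc(OC)cc1OC | starting material
2 | 2,4,6-trimethoxy-3-methylbenzaldehyde | O=Cc1c(OC)cc(OC)c(C)c1OC | intermediate
3 | ethyl (E)-3-(2,4,6-trimethoxy-3-methylphenyl)prop-2-enoate | CCOC(=O)/C=C/c1c(OC)cc(OC)c(C)c1OC | intermediate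
4 | ethyl 3-(2,4,6-trimethoxy-3-methylphenyl)propanoate | CCOC(=O)CCc1c(OC)cc(OC)c(C)c1OC | intermediate
5 | diethyl 1-ethoxy-3-(2,4,6-trimethoxy-3-methylphenyl)prop-1-en-1-yl phosphate (E/Z mixture, not isolated) | CCOC(=CCc1c(OC)cc(OC)c(C)c1OC)OP(=O)(OCC)OCC | intermediate
6 | 2-(3-ethoxyprop-2-yn-1-yl)-1,3,5-trimethoxy-4-methylbenzene | CCOC#CCc1c(OC)cc(OC)c(C)c1OC | intermediate
7 | 3-ethoxy-2-(2,4,6-trimethoxy-3-methylbenzyl)cyclobut-2-en-1-one | CCOC1=C(Cc2c(OC)cc(OC)c(C)c2OC)C(=O)C1 | intermediate
8 | 1-ethoxyprop-1-yne | CC#COCC | starting material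
9 | 3-ethoxy-2-(2,4,6-trimethoxy-3-methylbenzyl)buta-1,3-dien-1-one (not isolated) | C=C(OCC)C(Cc1c(OC)cc(OC)c(C)c1OC)=C=O | intermediate
10 | 3-ethoxy-4-(1-ethoxyethenyl)-2-methyl-4-(2,4,6-trimethoxy-3-methylbenzyl)cyclobut-2-en-1-one (racemic, not isolated) | CCOC(=C)C1(Cc2c(OC)cc(OC)c(C)c2OC)C(OCC)=C(C)C1=O | intermediate
11 | (3E)-3,5-diethoxy-2-methyl-4-(2,4,6-trimethoxy-3-methylbenzyl)hexa-1,3,5-trien-1-one (not isolated) | O=C=C(C)/C(OCC)=C(\C(OCC)=C)Cc1c(OC)cc(OC)c(C)c1OC | intermediate
12 | 3,5-diethoxy-2-methyl-4-(2,4,6-trimethoxy-3-methylbenzyl)cyclohexa-2,4-dien-1-one (not isolated) | O=C1CC(OCC)=C(Cc2c(OC)cc(OC)c(C)c2OC)C(OCC)=C1C | intermediate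
13 | 3,5-diethoxy-2-methyl-4-(2,4,6-trimethoxy-3-methylbenzyl)phenol | Oc1cc(OCC)c(Cc2c(OC)cc(OC)c(C)c2OC)c(OCC)c1C | intermediate
14 | 1,3-diethoxy-5-methoxy-4-methyl-2-(2,4,6-trimethoxy-3-methylbenzyl)benzene | COc1cc(OCC)c(Cc2c(OC)cc(OC)c(C)c2OC)c(OCC)c1C | intermediate
15 | 1-[3-(3-acetyl-2,4,6-trimethoxy-5-methylbenzyl)-2,4-diethoxy-6-methoxy-5-methylphenyl]ethan-1-one | CC(=O)c1c(OC)c(C)c(OCC)c(Cc2c(OC)c(C)c(OC)c(C(C)=O)c2OC)c1OCC | intermediate
16 | bis(3-acetyl-2,4,6-trihydroxy-5-methylphenyl)methane | CC(=O)c1c(O)c(C)c(O)c(Cc2c(O)c(C)c(O)c(C(C)=O)c2O)c1O | target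

Total step count: 9. Longest linear sequence: 9 steps (1 → 16).

**Steps most likely to fail**

1. Step 6. The ynol ether 8 may lose ethylene by retro-ene fragmentation at the temperature needed to open 7. The (2+2) addition to the fully substituted ketene carbon of 9 may also be slow, so that 9 dimerises or is consumed by the product phenol. The fallback sets out from 1 and comes back at 16, building the bridge between two preformed rings instead of building ring B. Acid-catalysed condensation of excess 1 with paraformaldehyde (cat. H2SO4, AcOH, rt) should give bis(2,4,6-trimethoxy-3-methylphenyl)methane F1. Double Friedel–Crafts acetylation (AcCl, SnCl4, CH2Cl2, −20 → 0 °C) should then give bis(3-acetyl-2,4,6-trimethoxy-5-methylphenyl)methane F2, and BBr3 in CH2Cl2 should cleave its six methyl ethers to 16.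

2. Step 4. The ester enolate may be phosphorylated on carbon instead of oxygen, or excess base may deprotonate the benzylic and propargylic CH2 of 6 and isomerise the alkyne to an allenyl ether. The fallback sets out from 2 and comes back at 6 by alkylating an acetylide instead of eliminating from an ester. NaBH4 in MeOH should give (2,4,6-trimethoxy-3-methylphenyl)methanol F3. PBr3 in Et2O at −20 °C should give 2-(bromomethyl)-1,3,5-trimethoxy-4-methylbenzene F4, which is kept cold and used at once because it ionises easily. SN2 alkylation of LiC≡COEt (from ethoxyethyne and n-BuLi, THF/HMPA, −78 → 0 °C) with F4 should then give 6.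

3. Step 8. The acylium ion or a proton may attack the bridge-bearing ring carbons (ipso attack), which would cut or scramble the diarylmethane. The fallback sets out from 14 and comes back at 15 under basic conditions. Double directed ortho-lithiation (n-BuLi, TMEDA, THF, 0 °C) at the two ring CH carbons that lie between alkoxy groups, followed by addition to acetaldehyde at −78 °C, should give 1-[3-[[3-(1-hydroxyethyl)-2,4,6-trimethoxy-5-methylphenyl]methyl]-2,4-diethoxy-6-methoxy-5-methylphenyl]ethan-1-ol F5 as a mixture of diastereomers. Oxidation of both alcohols with Dess–Martin periodinane in CH2Cl2 should give 15.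

**Further compounds**

F1 | step 6 | bis(2,4,6-trimethoxy-3-methylphenyl)methane | Cc1c(OC)cc(OC)c(Cc2c(OC)cc(OC)c(C)c2OC)c1OC
F2 | step 6 | bis(3-acetyl-2,4,6-trimethoxy-5-methylphenyl)methane | CC(=O)c1c(OC)c(C)c(OC)c(Cc2c(OC)c(C)c(OC)c(C(C)=O)c2OC)c1OC
F3 | step 4 | (2,4,6-trimethoxy-3-methylphenyl)methanol | OCc1c(OC)cc(OC)c(C)c1OC
F4 | step 4 | 2-(bromomethyl)-1,3,5-trimethoxy-4-methylbenzene | BrCc1c(OC)cc(OC)c(C)c1OC
F5 | step 8 | 1-[3-[[3-(1-hydroxyethyl)-2,4,6-trimethoxy-5-methylphenyl]methyl]-2,4-diethoxy-6-methoxy-5-methylphenyl]ethan-1-ol (mixture of diastereomers) | CC(O)c1c(OC)c(C)c(OCC)c(Cc2c(OC)c(C)c(OC)c(C(C)O)c2OC)c1OCC
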